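**Retrosynthetic overview**
1. Oxepine ring (closed last): aryl O–C(alkenyl) bond from the 2'-phenol and an alkenyl bromide on the C3 side chain, by copper-catalysed intramolecular coupling under base only.
2. Pyranone ring (ring C): acid cyclodehydration of an α-alkylated 1,3-diketone; the C3 side chain comes from C-alkylation with 1,2-dibromo-3-methylbut-2-ene (made from prenal).
3. Key C–C bond: crossed Claisen condensation of the ring A methyl ketone enolate with the ring B allyl benzoate.
4. Ring A ketone from phloroacetophenone: MOM/methyl differentiation, O-prenylation and para-Claisen–Cope shift (6-prenyl), then prenal chromenylation (dimethylpyran ring, formed first).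
5. Ring order: dimethylpyran, then pyranone, then oxepine; rings A and B are bought as arenes.

Assumption: the target has no stereocentre and no stereogenic double bond, so it is achiral and no asymmetric step is needed.

**Route**

Step 1
Reactants: 1 1-(2,4,6-trihydroxyphenyl)ethan-1-one (phloroacetophenone)
Product: 2 1-[2,6-dihydroxy-4-(methoxymethoxy)phenyl]ethan-1-one
Conditions: MOMCl (1.05 equiv), K2CO3 (1.1 equiv), acetone, 0 °C → rt
Reagents that add atoms: chloromethyl methyl ether (MOMCl), COCCl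
Why: Williamson-type MOM protection goes first to the 4-OH, the only hydroxyl not hydrogen-bonded to the acetyl group and the most acidic one.

Step 2
Reactants: 2 1-[2,6-dihydroxy-4-(methoxymethoxy)phenyl]ethan-1-one
Product: 3 1-[2-hydroxy-6-methoxy-4-(methoxymethoxy)phenyl]ethan-1-one
Conditions: Me2SO4 (1.05 equiv), K2CO3, acetone, 40 °C
Reagents that add atoms: dimethyl sulfate, COS(=O)(=O)OC
Why: Williamson O-methylation of one of two equivalent ortho hydroxyls stops cleanly at the mono-ether because the remaining hydroxyl is then locked in a strong hydrogen bond to the carbonyl.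

Step 3
Reactants: 3 1-[2-hydroxy-6-methoxy-4-(methoxymethoxy)phenyl]ethan-1-one
Product: 4 1-{2-methoxy-4-(methoxymethoxy)-6-[(3-methylbut-2-en-1-yl)oxy]phenyl}ethan-1-one
Conditions: prenyl bromide (1.3 equiv), K2CO3, DMF, 50 °C
Reagents that add atoms: 1-bromo-3-methylbut-2-ene (prenyl bromide), CC(C)=CCBr
Why: Williamson etherification of the chelated phenoxide with a reactive allylic bromide in a polar aprotic solvent gives the aryl prenyl ether needed for the rearrangement.

Step 4
Reactants: 4 1-{2-methoxy-4-(methoxymethoxy)-6-[(3-methylbut-2-en-1-yl)oxy]phenyl}ethan-1-one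
Product: 7 1-[6-hydroxy-2-methoxy-4-(methoxymethoxy)-3-(3-methylbut-2-en-1-yl)phenyl]ethan-1-one, via ortho-dienone 5 (not isolated), via para-dienone 6 (not isolated)
Conditions: PhNEt2, 200 °C, argon, sealed tube
Reagents that add atoms: none
Why: Aromatic para-Claisen rearrangement: a [3,3] Claisen shift gives the congested 1,1-dimethylallyl dienone 5, a second [3,3] Cope shift moves the group to the para carbon (dienone 6), and tautomerisation leaves a normal prenyl group exactly between the MOM and methyl ethers.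

Step 5
Reactants: 7 1-[6-hydroxy-2-methoxy-4-(methoxymethoxy)-3-(3-methylbut-2-en-1-yl)phenyl]ethan-1-one
Product: 8 1-[4,6-dihydroxy-2-methoxy-3-(3-methylbut-2-en-1-yl)phenyl]ethan-1-one
Conditions: conc. HCl (cat.), MeOH, rt
Reagents that add atoms: none
Why: Acid-catalysed acetal cleavage (transacetalisation of the MOM group to methanol) runs at room temperature, which is too mild to cyclise the ortho-prenylphenol to a chroman.

Step 6
Reactants: 8 1-[4,6-dihydroxy-2-methoxy-3-(3-methylbut-2-en-1-yl)phenyl]ethan-1-one; 9 3-methylbut-2-enal (prenal)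
Product: 11 1-[5-hydroxy-7-methoxy-2,2-dimethyl-8-(3-methylbut-2-en-1-yl)-2H-chromen-6-yl]ethan-1-one, via quinone methide 10 (not isolated)
Conditions: ethylenediammonium diacetate (20 mol%), xylene, 140 °C
Reagents that add atoms: none
Why: Formal [3+3] chromenylation: Knoevenagel-type condensation of iminium-activated prenal at the only unsubstituted ring carbon gives quinone methide 10, and oxa-6π electrocyclisation closes the dimethylpyran through the 4-oxygen so that the ketone-chelated hydroxyl is kept.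

Step 7
Reactants: 11 1-[5-hydroxy-7-methoxy-2,2-dimethyl-8-(3-methylbut-2-en-1-yl)-2H-chromen-6-yl]ethan-1-one
Product: 12 1-[7-methoxy-5-(methoxymethoxy)-2,2-dimethyl-8-(3-methylbut-2-en-1-yl)-2H-chromen-6-yl]ethan-1-one
Conditions: NaH, DMF, 0 °C; MOMCl, 0 °C → rt
Reagents that add atoms: chloromethyl methyl ether (MOMCl), COCCl
Why: Williamson MOM protection through the sodium phenoxide masks the chelated phenol, so that the two following base-mediated steps meet only one acidic site.

Step 8
Reactants: 13 2-hydroxy-4,5-dimethoxybenzoic acid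
Product: 14 prop-2-en-1-yl 4,5-dimethoxy-2-(prop-2-en-1-yloxy)benzoate
Conditions: allyl bromide (2.5 equiv), K2CO3 (3 equiv), DMF, 60 °C
Reagents that add atoms: 3-bromoprop-1-ene (allyl bromide), C=CCBr
Why: One-pot Williamson etherification and carboxylate alkylation gives an acid-stable allyl ether on the ring B phenol and an ester that serves as the acyl donor.

Step 9
Reactants: 9 3-methylbut-2-enal (prenal)
Product: 16 2-bromo-3-methylbut-2-enal, via dibromoaldehyde 15 (not isolated)
Conditions: Br2, CH2Cl2, −78 → 0 °C; then Et3N, 0 °C → rt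
Reagents that add atoms: bromine, BrBr
Why: Bromine addition to the alkene followed by E1cB dehydrobromination (loss of the acidic α-hydrogen and the tertiary β-bromide) is the standard α-bromination of an enal.

Step 10
Reactants: 16 2-bromo-3-methylbut-2-enal
Product: 17 2-bromo-3-methylbut-2-en-1-ol
Conditions: NaBH4, CeCl3·7H2O, MeOH, 0 °C
Reagents that add atoms: none
Why: Luche reduction delivers hydride 1,2 to the enal carbonyl and leaves the alkenyl bromide untouched.

Step 11
Reactants: 17 2-bromo-3-methylbut-2-en-1-ol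
Product: 18 1,2-dibromo-3-methylbut-2-ene
Conditions: CBr4, PPh3, CH2Cl2, 0 °C
Reagents that add atoms: carbon tetrabromide, BrC(Br)(Br)Br
Why: The Appel reaction turns the primary allylic alcohol into the bromide by substitution at the primary carbon under neutral conditions, with little allylic transposition.

Step 12
Reactants: 12 1-[7-methoxy-5-(methoxymethoxy)-2,2-dimethyl-8-(3-methylbut-2-en-1-yl)-2H-chromen-6-yl]ethan-1-one; 14 prop-2-en-1-yl 4,5-dimethoxy-2-(prop-2-en-1-yloxy)benzoate
Product: 19 1-[4,5-dimethoxy-2-(prop-2-en-1-yloxy)phenyl]-3-[7-methoxy-5-(methoxymethoxy)-2,2-dimethyl-8-(3-methylbut-2-en-1-yl)-2H-chromen-6-yl]propane-1,3-dione (mainly the enol tautomer)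
Conditions: NaH (3 equiv), THF, 65 °C; then cold 0.5 M HCl
Reagents that add atoms: none
Why: Crossed Claisen condensation: the sodium enolate of the methyl ketone, whose own di-ortho-substituted carbonyl is too hindered to self-condense, adds to the ester, allyloxide leaves, and irreversible deprotonation of the 1,3-diketone drives the reaction.

Step 13
Reactants: 19 the 1,3-diketone from step 12; 18 1,2-dibromo-3-methylbut-2-ene
Product: 20 2-(2-bromo-3-methylbut-2-en-1-yl)-1-[4,5-dimethoxy-2-(prop-2-en-1-yloxy)phenyl]-3-[7-methoxy-5-(methoxymethoxy)-2,2-dimethyl-8-(3-methylbut-2-en-1-yl)-2H-chromen-6-yl]propane-1,3-dione (racemic)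
Conditions: K2CO3, acetone, 55 °C
Reagents that add atoms: none
Why: C-alkylation of the soft 1,3-diketone enolate by SN2 at the primary allylic carbon installs the future C3 side chain with its alkenyl bromide; the new stereocentre forms racemic and is erased in step 14.

Step 14
Reactants: 20 the C-alkylated 1,3-diketone from step 13
Product: 23 3-(2-bromo-3-methylbut-2-en-1-yl)-2-[4,5-dimethoxy-2-(prop-2-en-1-yloxy)phenyl]-5-methoxy-8,8-dimethyl-6-(3-methylbut-2-en-1-yl)-4H,8H-benzo[1,2-b:3,4-b']dipyran-4-one, via free-phenol diketone 21 (not isolated), via hemiketal 22 (not isolated)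
Conditions: conc. HCl, MeOH–THF, 60 °C
Reagents that add atoms: none
Why: Acid-catalysed MOM cleavage frees the ring A phenol, which adds to the ring B carbonyl and loses water to the chromone (cyclodehydration of an ortho-hydroxyaryl 1,3-diketone), while the acid-stable allyl ether keeps the ring B oxygen out of the cyclisation.

Step 15
Reactants: 23 the 2'-allyloxy flavone from step 14
Product: 24 3-(2-bromo-3-methylbut-2-en-1-yl)-2-(2-hydroxy-4,5-dimethoxyphenyl)-5-methoxy-8,8-dimethyl-6-(3-methylbut-2-en-1-yl)-4H,8H-benzo[1,2-b:3,4-b']dipyran-4-one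
Conditions: Pd(PPh3)4 (5 mol%), morpholine (5 equiv), THF, rt
Reagents that add atoms: none
Why: Tsuji–Trost deallylation: zerovalent palladium ionises the aryl allyl ether at room temperature much faster than it inserts into the hindered tetrasubstituted alkenyl bromide, and morpholine traps the allyl group.

Step 16
Reactants: 24 the 2'-hydroxy flavone from step 15
Product: 25 CNP0192589.0 (flavone with 5,4',5'-trimethoxy groups, 6-prenyl group, 7,8-fused 2,2-dimethylpyran and a seven-membered 2'-O–C(=CMe2)–CH2–C3 oxepine bridge)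
Conditions: CuI (20 mol%), N,N-dimethylglycine (40 mol%), Cs2CO3 (2 equiv), dioxane, 100 °C; chromatography on Et3N-deactivated silica
Reagents that add atoms: none
Why: Ullmann-type C–O coupling with monovalent copper joins the caesium phenoxide and the alkenyl bromide, held close on the twisted aryl–chromone axis, into the seven-membered aryl enol ether without any acid, which the product would not tolerate.

**Compound list**
1 | 1-(2,4,6-trihydroxyphenyl)ethan-1-one (phloroacetophenone) | CC(=O)c1c(O)cc(O)cc1O | starting material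
2 | 1-[2,6-dihydroxy-4-(methoxymethoxy)phenyl]ethan-1-one | CC(=O)c1c(O)cc(OCOC)cc1O | intermediate
3 | 1-[2-hydroxy-6-methoxy-4-(methoxymethoxy)phenyl]ethan-1-one | CC(=O)c1c(O)cc(OCOC)cc1OC | intermediate
4 | 1-{2-methoxy-4-(methoxymethoxy)-6-[(3-methylbut-2-en-1-yl)oxy]phenyl}ethan-1-one | CC(=O)c1c(OCC=C(C)C)cc(OCOC)cc1OC | intermediate
5 | 2-acetyl-3-methoxy-5-(methoxymethoxy)-6-(2-methylbut-3-en-2-yl)cyclohexa-2,4-dien-1-one (ortho-dienone; racemic; not isolated) | CC(=O)C1=C(OC)C=C(OCOC)C(C(C)(C)C=C)C1=O | intermediate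
6 | 2-acetyl-3-methoxy-5-(methoxymethoxy)-4-(3-methylbut-2-en-1-yl)cyclohexa-2,5-dien-1-one (para-dienone; racemic; not isolated) | CC(=O)C1=C(OC)C(CC=C(C)C)C(OCOC)=CC1=O | intermediate
7 | 1-[6-hydroxy-2-methoxy-4-(methoxymethoxy)-3-(3-methylbut-2-en-1-yl)phenyl]ethan-1-one | CC(=O)c1c(O)cc(OCOC)c(CC=C(C)C)c1OC | intermediate
8 | 1-[4,6-dihydroxy-2-methoxy-3-(3-methylbut-2-en-1-yl)phenyl]ethan-1-one | CC(=O)c1c(O)cc(O)c(CC=C(C)C)c1OC | intermediate
9 | 3-methylbut-2-enal (prenal) | CC(C)=CC=O | starting material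
10 | 4-acetyl-5-hydroxy-3-methoxy-2-(3-methylbut-2-en-1-yl)-6-(3-methylbut-2-en-1-ylidene)cyclohexa-2,4-dien-1-one (quinone methide; not isolated) | CC(=O)C1=C(O)C(=CC=C(C)C)C(=O)C(CC=C(C)C)=C1OC | intermediate
11 | 1-[5-hydroxy-7-methoxy-2,2-dimethyl-8-(3-methylbut-2-en-1-yl)-2H-chromen-6-yl]ethan-1-one | CC(=O)c1c(O)c2C=CC(C)(C)Oc2c(CC=C(C)C)c1OC | intermediate
12 | 1-[7-methoxy-5-(methoxymethoxy)-2,2-dimethyl-8-(3-methylbut-2-en-1-yl)-2H-chromen-6-yl]ethan-1-one | CC(=O)c1c(OCOC)c2C=CC(C)(C)Oc2c(CC=C(C)C)c1OC | intermediate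
13 | 2-hydroxy-4,5-dimethoxybenzoic acid | COc1cc(O)c(cc1OC)C(O)=O | starting material
14 | prop-2-en-1-yl 4,5-dimethoxy-2-(prop-2-en-1-yloxy)benzoate | COc1cc(OCC=C)c(cc1OC)C(=O)OCC=C | intermediate
15 | 2,3-dibromo-3-methylbutanal (racemic; not isolated) | CC(C)(Br)C(Br)C=O | intermediate
16 | 2-bromo-3-methylbut-2-enal | CC(C)=C(Br)C=O | intermediate
17 | 2-bromo-3-methylbut-2-en-1-ol | CC(C)=C(Br)CO | intermediate
18 | 1,2-dibromo-3-methylbut-2-ene | CC(C)=C(Br)CBr | intermediate
19 | 1-[4,5-dimethoxy-2-(prop-2-en-1-yloxy)phenyl]-3-[7-methoxy-5-(methoxymethoxy)-2,2-dimethyl-8-(3-methylbut-2-en-1-yl)-2H-chromen-6-yl]propane-1,3-dione | COc1cc(OCC=C)c(cc1OC)C(=O)CC(=O)c1c(OCOC)c2C=CC(C)(C)Oc2c(CC=C(C)C)c1OC | intermediate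
20 | 2-(2-bromo-3-methylbut-2-en-1-yl)-1-[4,5-dimethoxy-2-(prop-2-en-1-yloxy)phenyl]-3-[7-methoxy-5-(methoxymethoxy)-2,2-dimethyl-8-(3-methylbut-2-en-1-yl)-2H-chromen-6-yl]propane-1,3-dione (racemic) | COc1cc(OCC=C)c(cc1OC)C(=O)C(CC(Br)=C(C)C)C(=O)c1c(OCOC)c2C=CC(C)(C)Oc2c(CC=C(C)C)c1OC | intermediate
21 | 2-(2-bromo-3-methylbut-2-en-1-yl)-1-[4,5-dimethoxy-2-(prop-2-en-1-yloxy)phenyl]-3-[5-hydroxy-7-methoxy-2,2-dimethyl-8-(3-methylbut-2-en-1-yl)-2H-chromen-6-yl]propane-1,3-dione (racemic; not isolated) | COc1cc(OCC=C)c(cc1OC)C(=O)C(CC(Br)=C(C)C)C(=O)c1c(O)c2C=CC(C)(C)Oc2c(CC=C(C)C)c1OC | intermediate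
22 | 3-(2-bromo-3-methylbut-2-en-1-yl)-2-[4,5-dimethoxy-2-(prop-2-en-1-yloxy)phenyl]-2-hydroxy-5-methoxy-8,8-dimethyl-6-(3-methylbut-2-en-1-yl)-2,3-dihydro-4H,8H-benzo[1,2-b:3,4-b']dipyran-4-one (hemiketal; mixture of stereoisomers; not isolated) | COc1cc(OCC=C)c(cc1OC)C1(O)Oc2c3C=CC(C)(C)Oc3c(CC=C(C)C)c(OC)c2C(=O)C1CC(Br)=C(C)C | intermediate
23 | 3-(2-bromo-3-methylbut-2-en-1-yl)-2-[4,5-dimethoxy-2-(prop-2-en-1-yloxy)phenyl]-5-methoxy-8,8-dimethyl-6-(3-methylbut-2-en-1-yl)-4H,8H-benzo[1,2-b:3,4-b']dipyran-4-one | COc1cc(OCC=C)c(cc1OC)-c1oc2c3C=CC(C)(C)Oc3c(CC=C(C)C)c(OC)c2c(=O)c1CC(Br)=C(C)C | intermediate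
24 | 3-(2-bromo-3-methylbut-2-en-1-yl)-2-(2-hydroxy-4,5-dimethoxyphenyl)-5-methoxy-8,8-dimethyl-6-(3-methylbut-2-en-1-yl)-4H,8H-benzo[1,2-b:3,4-b']dipyran-4-one | COc1cc(O)c(cc1OC)-c1oc2c3C=CC(C)(C)Oc3c(CC=C(C)C)c(OC)c2c(=O)c1CC(Br)=C(C)C | intermediate
25 | CNP0192589.0 (oxepine-bridged pyranoflavone; achiral) | COc1cc2c(cc1OC)-c1oc3c4c(c(CC=C(C)C)c(OC)c3c(=O)c1CC(=C(C)C)O2)OC(C)(C)C=C4 | target

**Summary**
Total steps: 16. Longest linear sequence: 12 steps (steps 1–7, then 12–16, from phloroacetophenone 1).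

**Steps most likely to fail, with fallbacks**

Step 16 (seven-membered C–O ring closure onto a tetrasubstituted alkenyl bromide; base-induced loss of HBr to an allene could compete). The fallback sets out from 24 and comes back at 25. The alkenyl bromide is first turned into a nucleophilic partner by Miyaura borylation (PdCl2(dppf), a divalent palladium precatalyst, B2pin2, KOAc, dioxane, 80 °C), which gives the pinacol alkenylboronate F1. The ring is then closed oxidatively by an intramolecular Chan–Lam coupling (Cu(OAc)2, divalent copper, Et3N, 4 Å sieves, air, CH2Cl2, rt), which forms the same aryl enol ether 25 at room temperature.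

Step 13 (O- instead of C-alkylation, or no reaction, at the hindered diketone). The fallback sets out from 12 and comes back at 20. The side chain is put on before the condensation: the kinetic lithium enolate of 12 (LiN(i-Pr)2, THF, −78 °C) is alkylated with 18 to give the 4-bromo-5-methylhex-4-en-1-one F2, where O-alkylation is not an issue. The crossed Claisen condensation of F2 with 14 (NaH or LiN(SiMe3)2, THF, 65 °C) then gives the α-substituted diketone 20 directly.

Step 6 (modest yield, or ring closure through the wrong hydroxyl, in the prenal chromenylation). The fallback sets out from 8 and comes back at 11. The free 4-OH alone is alkylated with 3-chloro-3-methylbut-1-yne (K2CO3, KI, acetone, 60 °C) to give the aryl 1,1-dimethylpropargyl ether F3. Heating F3 in PhNEt2 at 180 °C triggers a propargyl Claisen rearrangement to the only free ring carbon, then a [1,5]-hydrogen shift and oxa-6π closure, which can only give chromene 11 with the pyran oxygen coming from the 4-position.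

**Further compounds**
F1 | step 16 | 2-(2-hydroxy-4,5-dimethoxyphenyl)-5-methoxy-8,8-dimethyl-6-(3-methylbut-2-en-1-yl)-3-[3-methyl-2-(4,4,5,5-tetramethyl-1,3,2-dioxaborolan-2-yl)but-2-en-1-yl]-4H,8H-benzo[1,2-b:3,4-b']dipyran-4-one | COc1cc(O)c(cc1OC)-c1oc2c3C=CC(C)(C)Oc3c(CC=C(C)C)c(OC)c2c(=O)c1CC(B1OC(C)(C)C(C)(C)O1)=C(C)C
F2 | step 13 | 4-bromo-1-[7-methoxy-5-(methoxymethoxy)-2,2-dimethyl-8-(3-methylbut-2-en-1-yl)-2H-chromen-6-yl]-5-methylhex-4-en-1-one | CC(C)=C(Br)CCC(=O)c1c(OCOC)c2C=CC(C)(C)Oc2c(CC=C(C)C)c1OC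
F3 | step 6 | 1-{6-hydroxy-2-methoxy-3-(3-methylbut-2-en-1-yl)-4-[(2-methylbut-3-yn-2-yl)oxy]phenyl}ethan-1-one | CC(=O)c1c(O)cc(OC(C)(C)C#C)c(CC=C(C)C)c1OC
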